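Remark on the chemistry: the SMILES is read as an unbranched C37 acyl chain (36 alkyl carbons plus the carbonyl carbon) on the aliphatic oxygen of tyrosol, C45H82O3; the molecule has no stereocentre, so no SMILES below carries stereo-descriptors.

## Structural features

The target, 2-(4-hydroxyphenyl)ethyl heptatriacontanoate, is the ester of the primary aliphatic hydroxyl of tyrosol with an unbranched, saturated C37 acid; its only ring is a para-disubstituted benzene, joined to the chain through a CH2CH2–O–C(=O) link. There is no stereocentre and no double bond, so nothing stereochemical has to be set or preserved. The acyl chain (C1 = carbonyl, C37 = methyl) holds 35 contiguous methylene groups, C2 to C36, without a functional handle, and has an odd carbon count, so the acid is not one of the stock even-numbered fatty acids. Every C–C bond inside that run joins two unactivated sp3 carbons of the same polarity, and homologues differing by one or two carbons cannot be separated at this chain length, so the carbon count must be fixed by the construction and not by purification. The fragile groups are the free phenol (easily oxidised, and acylated in competition with the alcohol) and the single ester (hydrolysis, transesterification), so the second problem is to acylate the aliphatic and not the phenolic oxygen. The real difficulty is the chain, and the key step exploits its featureless interior: the C8–C9 bond is made by anodic decarboxylative coupling (mixed Kolbe electrolysis) of triacontanoic acid with monomethyl azelate, which joins two primary alkyl radicals of like polarity. The odd carbon count follows from arithmetic, since each partner loses one carbon as CO2: 29 + 8 = 37.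

## Logic of the disconnections

**9 to 7 and 8.** The bond cut is the ester bond between acyl carbon C1 and the aliphatic oxygen of the arylethyl unit. Cutting here separates the only electron-rich, anodically oxidisable part of 9 (the phenol ring, which arrives with 8) from the chain, so the chain can be built under oxidising conditions that the phenol would not survive. The gain is that 8 is a stock compound and 7 is a C37 chain with one functional group. The demand on the forward step is esterification of the primary aliphatic hydroxyl of 8 beside its free phenol without protecting groups, which points to equilibrating acid catalysis.

**7 to 5.** No skeletal bond is cut; the carboxyl O–H of 7 is exchanged for O–CH3 (functional group interchange). The reason is that in the key step only one carboxyl per partner may be electroactive, so the future C1 carboxyl must pass through as a neutral ester. The gain is that 5 becomes the direct product of a coupling. The demand is complete hydrolysis of a waxy, poorly soluble ester.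

**5 to 1 and 2 (through 3 and 4).** The bond cut is C8–C9. All interior bonds are alike in kind, so the position is chosen by what the fragments become: placing a carboxyl on each new terminus gives 1 (C30) and 2 (a C9 half-ester), both stock acids, and 29 + 8 carbons survive decarboxylation. The gain is that a C37 chain is reduced in one operation to two shelf acids, with no halide, organometallic or olefin to prepare. The demand is the union of two primary sp3 carbons of like polarity, which is possible only through the radicals 3 and 4 generated side by side; the coupling is statistical, so the cheap 2 must be used in excess and the self-coupling products must be separable from 5.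

## Other disconnections considered

Alternative 1: The first disconnection that comes to mind cuts the acyl C1–O bond with the whole chain already in place; the forward key step is base-mediated O-acylation of 8 with heptatriacontanoyl chloride A1. This removes only the eight-carbon arylethyl unit and leaves 7, the actual problem, as an assumed starting material, so a chain construction would still have to precede it. In addition, A1 with base acylates the phenoxide of 8 in competition with the alcohol, so protection and deprotection of the phenol would add two steps. The chosen plan keeps this ester bond as a protecting-group-free last step but solves the chain first.

Alternative 2: Cut C10–C11 as an alkene. The forward key step is cross-metathesis of 2-(4-hydroxyphenyl)ethyl undec-10-enoate A2 with octacos-1-ene A3 using RuCl2(=CHPh)(PCy3)(H2IMes) (second-generation Grubbs catalyst) to give 2-(4-hydroxyphenyl)ethyl heptatriacont-10-enoate A4 (E/Z mixture), followed by hydrogenation. The step count is the same (ester formation, metathesis, hydrogenation), and two terminal alkenes of equal reactivity couple as statistically as two radicals, so nothing is gained. The structural objection is that ruthenium hydrides formed from the catalyst can move a terminal double bond along the chain before metathesis; each migration changes the product length by one carbon, giving C36 and C38 homologues that cannot be removed from a C37 wax. In the Kolbe coupling the carbon count is fixed by the two acids, and the by-products differ by about twenty carbons or by a functional group.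

Alternative 3: Cut C15–C16 by a polar coupling. The forward key step is Li2CuCl4-catalysed alkylation of docosylmagnesium bromide A5 with methyl 15-bromopentadecanoate A6, which would give 5 and then use the same last two steps, so the length is equal. It is the standard polar construction and therefore not the unconventional cut asked for. Mechanistically, one partner must first be turned into a strongly basic organomagnesium reagent, which then has to choose the C–Br bond over the ester carbonyl of A6 at low temperature, where a C22 Grignard solution is barely soluble; Wurtz-type self-coupling accompanies the formation of A5. A6 is also an odd-numbered chain with two differentiated ends. The anodic coupling instead uses the carboxyl group, the native terminus of fatty acids and diacid half-esters, as a traceless handle on both partners, needs no anhydrous or inert technique, and tolerates the ester.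

Key step: step 1

## Route

Step 1
Reactants: 1 triacontanoic acid; 2 9-methoxy-9-oxononanoic acid (monomethyl azelate)
Product: 5 methyl heptatriacontanoate, via nonacosyl radical 3 (not isolated), via 8-methoxy-8-oxooctyl radical 4 (not isolated)
Conditions: 2 (6 equiv), KOH (0.05 equiv per CO2H), MeOH/pyridine (4:1), undivided cell, smooth platinum anode and cathode, 50–55 °C, constant current (ca. 0.25 A cm−2) to a faintly alkaline end point; cool to 0 °C, filter, silica (warm hexane to toluene)
Reagents that add atoms: none
Why: Mixed Kolbe electrolysis, the classical anodic chain extension of a fatty acid by a dicarboxylic half-ester, is the closest known reaction type and is used here unchanged. At smooth platinum and high current density the carboxylates of 1 and 2 form an adsorbed layer, are oxidised by one electron each and lose CO2 within the lifetime of the acyloxy radicals, so that the primary radicals 3 and 4 arise side by side at high local concentration and combine at diffusion-controlled rates to form the C8–C9 bond of 5, while the cathode only reduces protons to hydrogen. Both are unstabilised primary alkyl radicals of like polarity, so the union is statistical; the selectivity the step needs, cross- over self-coupling of the limiting acid 1, is secured by the sixfold excess of the cheap partner 2, which on statistical grounds (equal discharge rates assumed) should send about six of seven radicals 3 into 5. The two-electron (Hofer–Moest) path to carbocations is disfavoured by the substrates and the conditions: unbranched primary radicals without an α-heteroatom are hard to oxidise, and platinum, weakly acidic methanol and a low degree of neutralisation all favour radical coupling. The methyl ester of 2 lies seven methylenes from the reacting carbon, is not electroactive, and can only exchange methoxy for methoxy in methanol. No ring is closed and no stereocentre is formed. The carbon count of 5 is fixed by arithmetic (29 + 8 = 37) and cannot drift by one carbon, and the self-coupling products (a C58 alkane from 1, a C18 diester from 2) differ from the C38 monoester 5 so much in size and polarity that crystallisation from the cooled electrolyte and a silica filtration should remove them.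

Step 2
Reactants: 5 methyl heptatriacontanoate
Product: 7 heptatriacontanoic acid, via potassium heptatriacontanoate 6 (not isolated)
Conditions: KOH (5 equiv), EtOH/THF/H2O (5:5:1), reflux; then 2 M HCl, 60 °C; filter, recrystallise (toluene)
Reagents that add atoms: potassium hydroxide, [K+].[OH-]
Why: Saponification (BAc2) of an unhindered primary alkyl ester, made irreversible by formation of the carboxylate 6; THF keeps the waxy ester in solution at reflux. The chain carries no other functional group, and hot acidification should convert the soap 6 into 7, which crystallises on cooling.

Step 3
Reactants: 7 heptatriacontanoic acid; 8 tyrosol, 4-(2-hydroxyethyl)phenol
Product: 9 2-(4-hydroxyphenyl)ethyl heptatriacontanoate (target)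
Conditions: 8 (3 equiv), TsOH·H2O (0.1 equiv), toluene, reflux, Dean–Stark trap; wash with water and aq. NaHCO3, recrystallise (EtOAc/hexane)
Reagents that add atoms: none
Why: Fischer esterification under equilibrating acid catalysis with azeotropic removal of water: only the primary aliphatic hydroxyl of 8 is nucleophilic enough to add to the protonated acid, and an aryl ester, being the higher-energy ester, should not accumulate under reversible conditions, so the phenol needs no protection. Hot toluene dissolves 7 and 9, the excess of the water-soluble 8 is washed out afterwards, and no stereocentre is involved.

## Compound list

1 | triacontanoic acid | CCCCCCCCCCCCCCCCCCCCCCCCCCCCCC(=O)O | starting material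
2 | 9-methoxy-9-oxononanoic acid (monomethyl azelate) | COC(=O)CCCCCCCC(=O)O | starting material
3 | nonacosyl radical | [CH2]CCCCCCCCCCCCCCCCCCCCCCCCCCCC | intermediate
4 | 8-methoxy-8-oxooctyl radical | [CH2]CCCCCCC(=O)OC | intermediate
5 | methyl heptatriacontanoate | CCCCCCCCCCCCCCCCCCCCCCCCCCCCCCCCCCCCC(=O)OC | intermediate
6 | potassium heptatriacontanoate | CCCCCCCCCCCCCCCCCCCCCCCCCCCCCCCCCCCCC(=O)[O-].[K+] | intermediate
7 | heptatriacontanoic acid | CCCCCCCCCCCCCCCCCCCCCCCCCCCCCCCCCCCCC(=O)O | intermediate
8 | tyrosol, 4-(2-hydroxyethyl)phenol | OCCc1ccc(O)cc1 | starting material
9 | 2-(4-hydroxyphenyl)ethyl heptatriacontanoate | CCCCCCCCCCCCCCCCCCCCCCCCCCCCCCCCCCCCC(=O)OCCc1ccc(O)cc1 | target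

## Step count and least certain steps

Total step count: 3. Longest linear sequence: 3 steps (1 to 5 to 7 to 9).

**Step 1 (key step).** The most likely failure is loss of current efficiency and of cross-coupling through passivation of the anode. A film of the sparingly soluble potassium soap of 1, or of precipitating product, would raise the local anode potential and divert the reaction to two-electron oxidation (cation-derived ethers, alkenes and esters) and to solvent oxidation. Radical disproportionation and alkylation of the pyridine co-solvent by the radicals would reduce the yield further.

The fallback sets out from 1 and returns to the route at 7; it replaces the radical union by a polar acyl coupling followed by deoxygenation, with a carbon count of 30 + 7.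
- 1 is converted with oxalyl chloride and catalytic DMF in toluene at 50 °C into triacontanoyl chloride F1.
- Commercial ethyl 7-bromoheptanoate (CCOC(=O)CCCCCCBr) is converted by LiCl-promoted zinc insertion (Zn dust, LiCl, THF, 50 °C) into (7-ethoxy-7-oxoheptyl)zinc bromide F2.
- Negishi acylation of F2 with F1 (Pd(PPh3)4 cat., THF/toluene, 40 °C) should give ethyl 8-oxoheptatriacontanoate F3.
- Wolff–Kishner reduction in the Huang-Minlon manner (N2H4·H2O, KOH, diethylene glycol, 130 then 200 °C, HCl work-up) should remove the C8 carbonyl and saponify the ester in the same pot, passing through 6, to give 7.

**Step 3.** The most likely failure is incomplete conversion, because the esterification is an equilibrium and water removal from a dilute, waxy system is slow. Acid-promoted self-condensation of 8 (ether formation assisted by the electron-rich ring) and co-crystallisation of unreacted 7 with the product are further risks.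

The fallback sets out from 8, is joined by 7, and returns at 9; it changes to a protect–acylate–deprotect approach.
- 8 is benzylated at the phenol only (benzyl bromide, K2CO3, acetone, reflux; carbonate deprotonates only the phenol) to give 2-[4-(benzyloxy)phenyl]ethanol F4.
- Steglich esterification of F4 with 7 (DCC, DMAP cat., CH2Cl2/toluene, 35 °C) should give 2-[4-(benzyloxy)phenyl]ethyl heptatriacontanoate F5.
- Hydrogenolysis (H2, Pd/C, THF/EtOAc, 40 °C) should cleave the benzyl ether without touching the alkyl ester and give 9.

**Step 2.** The most likely failure is incomplete saponification: the ester and its potassium soap are poorly soluble and can form gels that enclose unreacted ester, and the soap may be incompletely protonated on work-up.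

The fallback sets out from 5 and returns at 9, bypassing 6 and 7. It is a direct acid-catalysed transesterification of 5 with 8 (3–5 equiv; TsOH·H2O cat., toluene, reflux, with the condensate returned through 4 Å molecular sieves to remove methanol). It relies on the same thermodynamic preference for the alkyl over the aryl ester and makes no new compound (F0).

## Further compounds

F1 | step 1 | triacontanoyl chloride | CCCCCCCCCCCCCCCCCCCCCCCCCCCCCC(=O)Cl
F2 | step 1 | (7-ethoxy-7-oxoheptyl)zinc bromide | CCOC(=O)CCCCCC[Zn]Br
F3 | step 1 | ethyl 8-oxoheptatriacontanoate | CCOC(=O)CCCCCCC(=O)CCCCCCCCCCCCCCCCCCCCCCCCCCCCC
F4 | step 3 | 2-[4-(benzyloxy)phenyl]ethanol | OCCc1ccc(OCc2ccccc2)cc1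
F5 | step 3 | 2-[4-(benzyloxy)phenyl]ethyl heptatriacontanoate | CCCCCCCCCCCCCCCCCCCCCCCCCCCCCCCCCCCCC(=O)OCCc1ccc(OCc2ccccc2)cc1
F0 | step 2 | none | none
A1 | alternative 1 | heptatriacontanoyl chloride | CCCCCCCCCCCCCCCCCCCCCCCCCCCCCCCCCCCCC(=O)Cl
A2 | alternative 2 | 2-(4-hydroxyphenyl)ethyl undec-10-enoate | C=CCCCCCCCCC(=O)OCCc1ccc(O)cc1
A3 | alternative 2 | octacos-1-ene | C=CCCCCCCCCCCCCCCCCCCCCCCCCCC
A4 | alternative 2 | 2-(4-hydroxyphenyl)ethyl heptatriacont-10-enoate (E/Z mixture) | CCCCCCCCCCCCCCCCCCCCCCCCCCC=CCCCCCCCCC(=O)OCCc1ccc(O)cc1
A5 | alternative 3 | docosylmagnesium bromide | CCCCCCCCCCCCCCCCCCCCCC[Mg]Br
A6 | alternative 3 | methyl 15-bromopentadecanoate | COC(=O)CCCCCCCCCCCCCCBr
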